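**Retrosynthetic overview**
- The target is opened at the C3 ester (Steglich, last step) and at the C11–O–aryl ether (Mitsunobu with bought umbelliferone), leaving a drima-5,8(12)-diene-3β,11-diol.
- The diol comes from a bicyclic allylsilane by Sakurai hydroxymethylation at C9, which sets C9 and places the exocyclic methylene.
- The bicyclic allylsilane comes from an acyclic 1,3-dien-9-yne by one Rh(I)-catalysed intramolecular [4+2] cycloaddition: rings A and B and the quaternary C10 form together, and the alkyne becomes the C5=C6 alkene.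
- The dienynol comes from methyl geranate: ozonolysis, allenylzinc propargylation (gem-dimethyl plus alkyne), ester to 2-(silylmethyl)diene, oxidation, CBS reduction (sets C3).
- Ring order: no ring until step 6, then A and B at once; the coumarin rings are bought.

Assumption: commercial methyl geranate is taken as the pure (2E)-isomer; positions in the bicyclic compounds are quoted in drimane numbering (C3 carbinol, C4 CMe2, C5=C6 ring alkene, C8=C12 exocyclic alkene, C9 bearing C11H2O, C10 angular C–CH3).

**Step 1**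
Reactants: 1 methyl (2E)-3,7-dimethylocta-2,6-dienoate (methyl geranate)
Product: 3 methyl (2E)-3-methyl-6-oxohex-2-enoate, via ozonide 2 (not isolated)
Conditions: O3 (1.0 equiv, Sudan Red 7B end point), CH2Cl2, −78 °C; then Me2S, −78 °C → rt
Reagents that add atoms: ozone, [O-][O+]=O
Why: Chemoselective ozonolysis with reductive work-up: ozone attacks the electron-rich 6,7-alkene much faster than the ester-conjugated 2,3-alkene, so one equivalent cleaves only the isopropylidene end to the aldehyde and no stereocentre is involved.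

**Step 2**
Reactants: 3 methyl (2E)-3-methyl-6-oxohex-2-enoate; 4 3-chloro-3-methylbut-1-yne
Product: 6 methyl (2E)-6-hydroxy-3,7,7-trimethylnon-2-en-8-ynoate (racemic), via allenylzinc chloride 5 (not isolated)
Conditions: Zn dust (activated with 1,2-dibromoethane/TMSCl, 2.5 equiv), THF, 0 °C → rt; sat. aq NH4Cl
Reagents that add atoms: none
Why: Zinc Barbier propargylation: the allenylzinc formed from the tertiary propargylic chloride adds to the aldehyde by SE2′ through a cyclic transition state, so the new C–C bond ends at the CMe2 carbon (future C4) next to the carbinol (future C3), the enoate is untouched, and the carbinol centre is left racemic because step 4 erases it.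

**Step 3**
Reactants: 6 methyl (2E)-6-hydroxy-3,7,7-trimethylnon-2-en-8-ynoate
Product: 8 (7E)-3,3,7-trimethyl-9-[(trimethylsilyl)methyl]deca-7,9-dien-1-yn-4-ol (racemic), via bis(silylmethyl)carbinol 7 (not isolated)
Conditions: Me3SiCH2MgCl (6 equiv), anhydrous CeCl3 (6 equiv), THF, −78 °C → rt; then silica gel, CH2Cl2, rt
Reagents that add atoms: (trimethylsilyl)methylmagnesium chloride, C[Si](C)(C)C[Mg]Cl
Why: Bunnelle allylsilane synthesis: CeCl3-promoted double 1,2-addition of the Grignard reagent to the ester gives the tertiary β-hydroxysilane, whose Peterson elimination on silica turns the enoate into the 2-(silylmethyl)-1,3-diene with the E alkene kept, while the OH and the alkyne C–H are only deprotonated and return on work-up.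

**Step 4**
Reactants: 8 (7E)-3,3,7-trimethyl-9-[(trimethylsilyl)methyl]deca-7,9-dien-1-yn-4-ol
Product: 9 (7E)-3,3,7-trimethyl-9-[(trimethylsilyl)methyl]deca-7,9-dien-1-yn-4-one
Conditions: Dess–Martin periodinane (1.3 equiv), NaHCO3, CH2Cl2, 0 °C → rt
Reagents that add atoms: none
Why: Dess–Martin oxidation under bicarbonate buffer converts the hindered secondary alcohol into the ketone without acid that would protodesilylate the allylsilane, and it removes the racemic centre so that C3 can be set by a reagent.

**Step 5**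
Reactants: 9 (7E)-3,3,7-trimethyl-9-[(trimethylsilyl)methyl]deca-7,9-dien-1-yn-4-one
Product: 10 (4S,7E)-3,3,7-trimethyl-9-[(trimethylsilyl)methyl]deca-7,9-dien-1-yn-4-ol
Conditions: (R)-2-methyl-CBS-oxazaborolidine (20 mol%), catecholborane (1.5 equiv), toluene, −78 → −40 °C; MeOH, then aq NaOH wash
Reagents that add atoms: none
Why: Corey–Bakshi–Shibata reduction: with the quaternary propargylic carbon as the large and the CH2 chain as the small substituent, the (R)-oxazaborolidine delivers hydride to the face that gives the (S)-carbinol (C3 of the target), and catecholborane at low temperature does not hydroborate the alkyne or the diene.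

**Step 6**
Reactants: 10 (4S,7E)-3,3,7-trimethyl-9-[(trimethylsilyl)methyl]deca-7,9-dien-1-yn-4-ol
Product: 11 (2S,4aR)-1,1,4a-trimethyl-6-[(trimethylsilyl)methyl]-1,2,3,4,4a,7-hexahydronaphthalen-2-ol
Conditions: [Rh(cod)Cl]2 (2.5 mol%), AgSbF6 (5 mol%), (R)-DTBM-SEGPHOS (5.5 mol%; the (S)-ligand is used instead if the first run favours the C10 epimer), ClCH2CH2Cl, 60 °C; chromatography
Reagents that add atoms: none
Why: Proposed new method: cationic Rh(I) binds the alkyne and the s-cis diene, oxidative cyclisation forms the C5–C10 bond (ring A, quaternary C10) and reductive elimination of the allyl rhodacycle forms C6–C7 (ring B), giving the 5,8-diene in one operation; the closest known reaction type is the Rh(I)- or Ni(0)-catalysed intramolecular [4+2] cycloaddition of unactivated dienynes, also known in enantioselective form with chiral bisphosphines; new here are the fully substituted diene terminus that becomes the angular C10 and its control by the ligand, since the remote C3 carbinol gives little bias, so the minor C10 epimer is a separable diastereomer and the enantiopurity stays that of step 5.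

**Step 7**
Reactants: 11 (2S,4aR)-1,1,4a-trimethyl-6-[(trimethylsilyl)methyl]-1,2,3,4,4a,7-hexahydronaphthalen-2-ol
Product: 12 (2S,4aR,5R)-5-(hydroxymethyl)-1,1,4a-trimethyl-6-methylidene-1,2,3,4,4a,5,6,7-octahydronaphthalen-2-ol
Conditions: paraformaldehyde (1.5 equiv), Me2AlCl (3.5 equiv), CH2Cl2, −78 → −20 °C; aq Rochelle salt
Reagents that add atoms: formaldehyde (from paraformaldehyde), C=O
Why: Hosomi–Sakurai hydroxymethylation: the Me2AlCl–formaldehyde complex attacks the γ-carbon C9 of the allylsilane and loss of the silyl group moves the alkene to the exocyclic C8=C12 position; the new C9–C11 bond forms axially on the face anti to the angular C10 methyl, giving the 9α-CH2OH (5R), while the far less nucleophilic C5=C6 alkene and the C3–OH (carried as aluminium alkoxide) are not touched.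

**Step 8**
Reactants: 12 (2S,4aR,5R)-5-(hydroxymethyl)-1,1,4a-trimethyl-6-methylidene-1,2,3,4,4a,5,6,7-octahydronaphthalen-2-ol; 13 7-hydroxy-2H-chromen-2-one (umbelliferone)
Product: 14 7-{[(1R,6S,8aR)-6-hydroxy-5,5,8a-trimethyl-2-methylidene-1,2,3,5,6,7,8,8a-octahydronaphthalen-1-yl]methoxy}-2H-chromen-2-one
Conditions: PPh3 (1.5 equiv), DIAD (1.5 equiv), THF, 0 °C → rt
Reagents that add atoms: none
Why: Mitsunobu etherification: only the primary C11–OH forms the alkoxyphosphonium and is displaced by the acidic phenol of umbelliferone, the neopentyl-type secondary C3–OH next to the gem-dimethyl group stays free, and no stereocentre is touched because C11 is a CH2.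

**Step 9**
Reactants: 14 7-{[(1R,6S,8aR)-6-hydroxy-5,5,8a-trimethyl-2-methylidene-1,2,3,5,6,7,8,8a-octahydronaphthalen-1-yl]methoxy}-2H-chromen-2-one; 15 3-hydroxy-3-methylbutanoic acid
Product: 16 (2S,4aR,5R)-1,1,4a-trimethyl-6-methylidene-5-{[(2-oxo-2H-chromen-7-yl)oxy]methyl}-1,2,3,4,4a,5,6,7-octahydronaphthalen-2-yl 3-hydroxy-3-methylbutanoate
Conditions: 15 (3 equiv), EDC·HCl (3 equiv), DMAP (1 equiv), CH2Cl2, rt → 35 °C
Reagents that add atoms: none
Why: Steglich esterification: the DMAP acylpyridinium of 15 acylates the equatorial C3–OH with retention, the tertiary hydroxyl of the acid is too hindered to self-acylate, and the coumarin, the ether and both alkenes are inert.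

**Compound list**
1 | methyl (2E)-3,7-dimethylocta-2,6-dienoate (methyl geranate) | COC(=O)/C=C(\C)CCC=C(C)C | starting material
2 | methyl (2E)-5-(5,5-dimethyl-1,2,4-trioxolan-3-yl)-3-methylpent-2-enoate (ozonide) | COC(=O)/C=C(\C)CCC1OOC(C)(C)O1 | intermediate
3 | methyl (2E)-3-methyl-6-oxohex-2-enoate | COC(=O)/C=C(\C)CCC=O | intermediate
4 | 3-chloro-3-methylbut-1-yne | C#CC(C)(C)Cl | starting material
5 | chloro(3-methylbuta-1,2-dien-1-yl)zinc (allenylzinc chloride) | CC(C)=C=C[Zn]Cl | intermediate
6 | methyl (2E)-6-hydroxy-3,7,7-trimethylnon-2-en-8-ynoate (racemic) | COC(=O)/C=C(\C)CCC(O)C(C)(C)C#C | intermediate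
7 | (3E)-4,8,8-trimethyl-1-(trimethylsilyl)-2-[(trimethylsilyl)methyl]dec-3-en-9-yne-2,7-diol (racemic, present as its alkoxide) | C#CC(C)(C)C(O)CC/C(C)=C/C(O)(C[Si](C)(C)C)C[Si](C)(C)C | intermediate
8 | (7E)-3,3,7-trimethyl-9-[(trimethylsilyl)methyl]deca-7,9-dien-1-yn-4-ol (racemic) | C#CC(C)(C)C(O)CC/C(C)=C/C(=C)C[Si](C)(C)C | intermediate
9 | (7E)-3,3,7-trimethyl-9-[(trimethylsilyl)methyl]deca-7,9-dien-1-yn-4-one | C#CC(C)(C)C(=O)CC/C(C)=C/C(=C)C[Si](C)(C)C | intermediate
10 | (4S,7E)-3,3,7-trimethyl-9-[(trimethylsilyl)methyl]deca-7,9-dien-1-yn-4-ol | C#CC(C)(C)[C@@H](O)CC/C(C)=C/C(=C)C[Si](C)(C)C | intermediate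
11 | (2S,4aR)-1,1,4a-trimethyl-6-[(trimethylsilyl)methyl]-1,2,3,4,4a,7-hexahydronaphthalen-2-ol | C[Si](C)(C)CC1=C[C@@]2(C)CC[C@H](O)C(C)(C)C2=CC1 | intermediate
12 | (2S,4aR,5R)-5-(hydroxymethyl)-1,1,4a-trimethyl-6-methylidene-1,2,3,4,4a,5,6,7-octahydronaphthalen-2-ol | C=C1CC=C2C(C)(C)[C@@H](O)CC[C@]2(C)[C@@H]1CO | intermediate
13 | 7-hydroxy-2H-chromen-2-one (umbelliferone) | Oc1ccc2ccc(=O)oc2c1 | starting material
14 | 7-{[(1R,6S,8aR)-6-hydroxy-5,5,8a-trimethyl-2-methylidene-1,2,3,5,6,7,8,8a-octahydronaphthalen-1-yl]methoxy}-2H-chromen-2-one | C=C1CC=C2C(C)(C)[C@@H](O)CC[C@]2(C)[C@@H]1COc1ccc2ccc(=O)oc2c1 | intermediate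
15 | 3-hydroxy-3-methylbutanoic acid | CC(C)(O)CC(=O)O | starting material
16 | (2S,4aR,5R)-1,1,4a-trimethyl-6-methylidene-5-{[(2-oxo-2H-chromen-7-yl)oxy]methyl}-1,2,3,4,4a,5,6,7-octahydronaphthalen-2-yl 3-hydroxy-3-methylbutanoate | C=C1CC=C2C(C)(C)[C@@H](OC(=O)CC(C)(C)O)CC[C@]2(C)[C@@H]1COc1ccc2ccc(=O)oc2c1 | target

**Totals**
Total step count: 9. Longest linear sequence: 9 steps (1 → 16).

**Three steps most likely to fail**

Step 6 (Rh-catalysed double ring closure). The fully substituted diene terminus may resist oxidative cyclisation, or the C10 selectivity may be low. The fallback sets out from 10 and comes back at 11; it makes the alkyne an activated dienophile and closes both rings thermally. The dimagnesium salt of 10 (EtMgBr, 2.2 equiv, THF, 0 °C) is sulfinylated with methyl 4-methylbenzenesulfinate to give the alkynyl sulfoxide (4S,7E)-3,3,7-trimethyl-1-(4-methylbenzenesulfinyl)-9-[(trimethylsilyl)methyl]deca-7,9-dien-1-yn-4-ol F1 as a mixture at sulfur. Heating F1 in toluene at 120 °C gives, by intramolecular Diels–Alder reaction, the bicyclic vinyl sulfoxide (2S,4aR)-1,1,4a-trimethyl-8-(4-methylbenzenesulfinyl)-6-[(trimethylsilyl)methyl]-1,2,3,4,4a,7-hexahydronaphthalen-2-ol F2 together with its C10 epimer. Sulfoxide–lithium exchange (t-BuLi, THF, −78 °C) and protonation with MeOH remove the sulfinyl group and give 11, which is separated by chromatography from the C10 epimer (2S,4aS)-1,1,4a-trimethyl-6-[(trimethylsilyl)methyl]-1,2,3,4,4a,7-hexahydronaphthalen-2-ol F3.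

Step 8 (Mitsunobu etherification). The axial, β-branched C11–OH next to the quaternary C10 may be displaced too slowly. The fallback sets out from 11 (with 13) and comes back at 14; it puts the aryloxy group on the one-carbon electrophile, so that the C9–C11 bond is formed with the ether already in place. Umbelliferone 13 is alkylated with chloromethyl methyl sulfide (NaH, DMF) to 7-[(methylsulfanyl)methoxy]-2H-chromen-2-one F4. SO2Cl2 (CH2Cl2, 0 °C) converts F4 into 7-(chloromethoxy)-2H-chromen-2-one F5. A Sakurai reaction of allylsilane 11 with F5 (SnCl4 or ZnBr2, CH2Cl2, −78 °C), with the same anti-to-methyl attack at C9, gives 14 directly.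

Step 9 (esterification). The hindered C3–OH and the free β-hydroxy acid may give low conversion or N-acylurea. The fallback sets out from 14 and comes back at 16; it builds the side chain by C–C bond formation. Bromoacetyl bromide and pyridine (CH2Cl2, 0 °C) give the bromoacetate (2S,4aR,5R)-1,1,4a-trimethyl-6-methylidene-5-{[(2-oxo-2H-chromen-7-yl)oxy]methyl}-1,2,3,4,4a,5,6,7-octahydronaphthalen-2-yl 2-bromoacetate F6. A Reformatsky reaction of F6 (activated Zn, excess acetone, THF, 40 °C) adds the zinc enolate to acetone and gives 16.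

**Further compounds**
F1 | step 6 | (4S,7E)-3,3,7-trimethyl-1-(4-methylbenzenesulfinyl)-9-[(trimethylsilyl)methyl]deca-7,9-dien-1-yn-4-ol (mixture at sulfur) | Cc1ccc(cc1)S(=O)C#CC(C)(C)[C@@H](O)CC/C(C)=C/C(=C)C[Si](C)(C)C
F2 | step 6 | (2S,4aR)-1,1,4a-trimethyl-8-(4-methylbenzenesulfinyl)-6-[(trimethylsilyl)methyl]-1,2,3,4,4a,7-hexahydronaphthalen-2-ol (mixture at sulfur) | C[Si](C)(C)CC1=C[C@@]2(C)CC[C@H](O)C(C)(C)C2=C(C1)S(=O)c1ccc(C)cc1
F3 | step 6 | (2S,4aS)-1,1,4a-trimethyl-6-[(trimethylsilyl)methyl]-1,2,3,4,4a,7-hexahydronaphthalen-2-ol | C[Si](C)(C)CC1=C[C@]2(C)CC[C@H](O)C(C)(C)C2=CC1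
F4 | step 8 | 7-[(methylsulfanyl)methoxy]-2H-chromen-2-one | CSCOc1ccc2ccc(=O)oc2c1
F5 | step 8 | 7-(chloromethoxy)-2H-chromen-2-one | ClCOc1ccc2ccc(=O)oc2c1
F6 | step 9 | (2S,4aR,5R)-1,1,4a-trimethyl-6-methylidene-5-{[(2-oxo-2H-chromen-7-yl)oxy]methyl}-1,2,3,4,4a,5,6,7-octahydronaphthalen-2-yl 2-bromoacetate | C=C1CC=C2C(C)(C)[C@@H](OC(=O)CBr)CC[C@]2(C)[C@@H]1COc1ccc2ccc(=O)oc2c1
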